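Ring B is not taken from an arene but grown from dibenzyl squarate. The four-membered ring supplies C2'–C5' with all four contiguous oxygen atoms; a 2-lithiated acrolein acetal supplies C1', C6' and the carbon that becomes C2 of the pyranone ring C. The precursor is a 4-methoxy-4-(1-substituted vinyl)cyclobutenone. On heating it opens to a dienylketene that closes the C5'–C6' bond and aromatises, so ring B appears in one operation with O at C2', C3', C4', C5', carbon at C1' and hydrogen at C6', exactly the pattern the target needs. Benzyl ethers mark O3' and O4' for later differentiation; a chalcone–flavone sequence with ring A completes the synthesis.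

Key step: step 3

Remark on the chemistry: the tertiary alkoxide from the squarate addition is capped as its methyl ether in the same flask, so the ring expansion gives a mono-phenol rather than an air-sensitive hydroquinone with a free hydroxyl next to the acetal; the carbon skeleton, the bond formed and the ring closed are unchanged. Benzyl alcohol, benzyl bromide, MeI and MeOTf are treated as reagents and carry no number.

Step 1
Reactants: 1 squaric acid
Product: 2 3,4-bis(benzyloxy)cyclobut-3-ene-1,2-dione (dibenzyl squarate)
Conditions: BnOH (3 equiv), PhMe, reflux, Dean–Stark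
Reagents that add atoms: benzyl alcohol, OCc1ccccc1
Why: Squaric acid is a strong vinylogous acid that esterifies with primary alcohols on azeotropic removal of water without added catalyst, the standard vinylogous Fischer esterification used for dialkyl squarates.

Step 2
Reactants: 2 dibenzyl squarate; 3 2-bromo-3,3-diethoxyprop-1-ene
Product: 6 2,3-bis(benzyloxy)-4-(3,3-diethoxyprop-1-en-2-yl)-4-methoxycyclobut-2-en-1-one (racemic), via 2-lithio-3,3-diethoxyprop-1-ene 4 (not isolated), via lithium cyclobutenolate 5 (not isolated)
Conditions: 3, t-BuLi (2.0 equiv), THF, −78 °C; cannulate into 2, THF, −78 °C; then MeOTf, −78 to 0 °C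
Reagents that add atoms: methyl trifluoromethanesulfonate, COS(=O)(=O)C(F)(F)F
Why: Bromine–lithium exchange gives the vinyllithium, which should add 1,2 to one of the two equivalent squarate carbonyls at low temperature, and the resulting lithium alkoxide is O-methylated in situ by MeOTf; the new C4 stereocentre forms as a racemate and is erased in step 3.

Step 3
Reactants: 6 2,3-bis(benzyloxy)-4-(3,3-diethoxyprop-1-en-2-yl)-4-methoxycyclobut-2-en-1-one
Product: 9 2,3-bis(benzyloxy)-5-(diethoxymethyl)-4-methoxyphenol, via dienylketene 7 (not isolated), via cyclohexa-2,4-dienone 8 (not isolated)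
Conditions: PhMe (degassed, 0.02 M), reflux, Ar
Reagents that add atoms: none
Why: Heating triggers conrotatory 4π opening of the cyclobutenone (C1–C4 cleavage) to dienylketene 7, whose ketene carbon (future C5') bonds to the vinyl CH2 terminus (future C6') in a 6π electrocyclisation to dienone 8, and enolisation of 8 gives the phenol. The closest known reaction type is the Moore ring expansion of squarate-derived 4-alkenyl cyclobutenones carrying a 4-hydroxy, 4-alkoxy or 4-siloxy group, which gives hydroquinones and their monoethers. Ring B is closed by a thermal disrotatory 6π electrocyclic closure that forms only the C5'–C6' bond, the other five ring bonds being already present in 7. No stereocentre is formed and the racemic C4 centre of 6 disappears, so nothing has to be controlled there. The selectivity required is torquoselectivity: the alkenyl group must turn inward to lie cis to the ketene, which the strong outward preference of the C4 methoxy donor enforces, and reversible ring opening returns any wrongly opened ketene to 6. Regiochemistry is not an issue because the two halves of the squarate are equivalent, and the 1-substituted vinyl group offers an unhindered CH2 terminus, so C6' ends as the only ring CH.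

Step 4
Reactants: 9 2,3-bis(benzyloxy)-5-(diethoxymethyl)-4-methoxyphenol
Product: 10 2,3-bis(benzyloxy)-5-(diethoxymethyl)-1,4-dimethoxybenzene
Conditions: MeI, K2CO3, acetone, reflux
Reagents that add atoms: iodomethane, CI
Why: Williamson O-methylation of the single, unhindered phenol under basic conditions should leave the acetal and the benzyl ethers untouched.

Step 5
Reactants: 10 2,3-bis(benzyloxy)-5-(diethoxymethyl)-1,4-dimethoxybenzene
Product: 12 3,4-dihydroxy-2,5-dimethoxybenzaldehyde, via catechol diethyl acetal 11 (not isolated)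
Conditions: H2 (1 atm), Pd/C, EtOAc, rt; filter; then 1 M HCl, THF, rt
Reagents that add atoms: water, O
Why: Catalytic hydrogenolysis of the two aryl benzyl ethers is run while the formyl group is still masked, so that it cannot be reduced, and the electron-rich aryl acetal is then hydrolysed by dilute acid.

Step 6
Reactants: 12 3,4-dihydroxy-2,5-dimethoxybenzaldehyde
Product: 13 4-(benzyloxy)-3-hydroxy-2,5-dimethoxybenzaldehyde
Conditions: BnBr (1.05 equiv), NaHCO3, NaI (cat.), DMF, 40 °C
Reagents that add atoms: benzyl bromide, BrCc1ccccc1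
Why: The C4 hydroxyl para to the formyl group is the more acidic one, so a weak base should generate mainly the C4 phenoxide and a regioselective Williamson mono-benzylation follows, as is known for 3,4-dihydroxybenzaldehyde.

Step 7
Reactants: 13 4-(benzyloxy)-3-hydroxy-2,5-dimethoxybenzaldehyde
Product: 14 4-(benzyloxy)-2,3,5-trimethoxybenzaldehyde
Conditions: MeI, K2CO3, DMF, rt
Reagents that add atoms: iodomethane, CI
Why: Williamson methylation of the one remaining phenol fixes the C3' methyl ether next to the benzyl-protected C4' oxygen.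

Step 8
Reactants: 15 2,4,6-trihydroxyacetophenone
Product: 16 1-[2,4-bis(benzyloxy)-6-hydroxyphenyl]ethan-1-one
Conditions: BnBr (2.05 equiv), K2CO3, DMF, rt
Reagents that add atoms: benzyl bromide, BrCc1ccccc1
Why: One ortho hydroxyl stays locked in a hydrogen bond to the acetyl carbonyl and is the least nucleophilic, so a two-fold Williamson benzylation should stop at the 4,6-dibenzyl ether.

Step 9
Reactants: 14 4-(benzyloxy)-2,3,5-trimethoxybenzaldehyde; 16 1-[2,4-bis(benzyloxy)-6-hydroxyphenyl]ethan-1-one
Product: 17 (E)-1-[2,4-bis(benzyloxy)-6-hydroxyphenyl]-3-[4-(benzyloxy)-2,3,5-trimethoxyphenyl]prop-2-en-1-one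
Conditions: KOH (50% aq.), EtOH/THF, rt
Reagents that add atoms: none
Why: Claisen–Schmidt condensation of the methyl ketone enolate with the non-enolisable aldehyde, followed by E1cB dehydration, should give the conjugated enone as its thermodynamically favoured E isomer.

Step 10
Reactants: 17 (E)-1-[2,4-bis(benzyloxy)-6-hydroxyphenyl]-3-[4-(benzyloxy)-2,3,5-trimethoxyphenyl]prop-2-en-1-one
Product: 18 5,7-bis(benzyloxy)-2-[4-(benzyloxy)-2,3,5-trimethoxyphenyl]-4H-chromen-4-one
Conditions: I2 (10 mol%), DMSO, 130 °C
Reagents that add atoms: none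
Why: Iodine-catalysed oxidative cyclisation of a 2'-hydroxychalcone in DMSO (oxa-Michael closure of ring C, then dehydrogenation with DMSO as terminal oxidant) is the standard flavone synthesis and tolerates aryl benzyl and methyl ethers.

Step 11
Reactants: 18 5,7-bis(benzyloxy)-2-[4-(benzyloxy)-2,3,5-trimethoxyphenyl]-4H-chromen-4-one
Product: 19 5,7,4'-trihydroxy-2',3',5'-trimethoxyflavone
Conditions: H2 (1 atm), Pd/C, THF/MeOH, rt
Reagents that add atoms: none
Why: Hydrogenolysis of the three aryl benzyl ethers should free the C5, C7 and C4' hydroxyls while the methyl ethers and the chromone stay intact.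

Compound list
1 | squaric acid (3,4-dihydroxycyclobut-3-ene-1,2-dione) | O=C1C(O)=C(O)C1=O | starting material
2 | 3,4-bis(benzyloxy)cyclobut-3-ene-1,2-dione (dibenzyl squarate) | O=C1C(=O)C(OCc2ccccc2)=C1OCc1ccccc1 | intermediate
3 | 2-bromo-3,3-diethoxyprop-1-ene | C=C(Br)C(OCC)OCC | starting material
4 | 2-lithio-3,3-diethoxyprop-1-ene (not isolated) | [Li]C(=C)C(OCC)OCC | intermediate
5 | lithium 2,3-bis(benzyloxy)-1-(3,3-diethoxyprop-1-en-2-yl)-4-oxocyclobut-2-en-1-olate (racemic, not isolated) | [Li]OC1(C(=C)C(OCC)OCC)C(=O)C(OCc2ccccc2)=C1OCc1ccccc1 | intermediate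
6 | 2,3-bis(benzyloxy)-4-(3,3-diethoxyprop-1-en-2-yl)-4-methoxycyclobut-2-en-1-one (racemic) | O=C1C(OCc2ccccc2)=C(OCc2ccccc2)C1(OC)C(=C)C(OCC)OCC | intermediate
7 | (3Z)-2,3-bis(benzyloxy)-5-(diethoxymethyl)-4-methoxyhexa-1,3,5-trien-1-one (dienylketene, not isolated) | O=C=C(OCc1ccccc1)/C(OCc1ccccc1)=C(/OC)C(=C)C(OCC)OCC | intermediate
8 | 2,3-bis(benzyloxy)-5-(diethoxymethyl)-4-methoxycyclohexa-2,4-dien-1-one (not isolated) | O=C1CC(C(OCC)OCC)=C(OC)C(OCc2ccccc2)=C1OCc1ccccc1 | intermediate
9 | 2,3-bis(benzyloxy)-5-(diethoxymethyl)-4-methoxyphenol | Oc1cc(C(OCC)OCC)c(OC)c(OCc2ccccc2)c1OCc1ccccc1 | intermediate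
10 | 2,3-bis(benzyloxy)-5-(diethoxymethyl)-1,4-dimethoxybenzene | COc1cc(C(OCC)OCC)c(OC)c(OCc2ccccc2)c1OCc1ccccc1 | intermediate
11 | 4-(diethoxymethyl)-3,6-dimethoxybenzene-1,2-diol (not isolated) | COc1cc(C(OCC)OCC)c(OC)c(O)c1O | intermediate
12 | 3,4-dihydroxy-2,5-dimethoxybenzaldehyde | COc1cc(C=O)c(OC)c(O)c1O | intermediate
13 | 4-(benzyloxy)-3-hydroxy-2,5-dimethoxybenzaldehyde | COc1cc(C=O)c(OC)c(O)c1OCc1ccccc1 | intermediate
14 | 4-(benzyloxy)-2,3,5-trimethoxybenzaldehyde | COc1cc(C=O)c(OC)c(OC)c1OCc1ccccc1 | intermediate
15 | 2,4,6-trihydroxyacetophenone | CC(=O)c1c(O)cc(O)cc1O | starting material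
16 | 1-[2,4-bis(benzyloxy)-6-hydroxyphenyl]ethan-1-one | CC(=O)c1c(O)cc(OCc2ccccc2)cc1OCc1ccccc1 | intermediate
17 | (E)-1-[2,4-bis(benzyloxy)-6-hydroxyphenyl]-3-[4-(benzyloxy)-2,3,5-trimethoxyphenyl]prop-2-en-1-one | COc1cc(/C=C/C(=O)c2c(O)cc(OCc3ccccc3)cc2OCc2ccccc2)c(OC)c(OC)c1OCc1ccccc1 | intermediate
18 | 5,7-bis(benzyloxy)-2-[4-(benzyloxy)-2,3,5-trimethoxyphenyl]-4H-chromen-4-one | COc1cc(-c2cc(=O)c3c(OCc4ccccc4)cc(OCc4ccccc4)cc3o2)c(OC)c(OC)c1OCc1ccccc1 | intermediate
19 | 5,7,4'-trihydroxy-2',3',5'-trimethoxyflavone | COc1cc(-c2cc(=O)c3c(O)cc(O)cc3o2)c(OC)c(OC)c1O | target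

Total step count: 11
Longest linear sequence: 10 steps (steps 1–7 and 9–11; step 8 is the ring A branch)

Steps most likely to fail

Step 2. The hindered lithium alkoxide 5 may be captured only in part by MeOTf, and alkoxide left free on warming can open the four-membered ring. The fallback sets out from 5 (made from 2 and 3 as before) and returns at 10; it puts on both methyl groups after the ring expansion. The cold mixture is quenched with aqueous NH4Cl to give the free carbinol 2,3-bis(benzyloxy)-4-(3,3-diethoxyprop-1-en-2-yl)-4-hydroxycyclobut-2-en-1-one F1 (racemic). Heating F1 in degassed PhMe under Ar should give, by the same ring opening (hydroxyl outward) and 6π closure, the hydroquinone 2,3-bis(benzyloxy)-5-(diethoxymethyl)benzene-1,4-diol F2. This is kept under Ar and methylated at once on both phenols (MeI, K2CO3, DMF) to give 10.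

Step 3. The dienylketene may be consumed by oligomerisation or by adventitious nucleophiles faster than it undergoes the 6π closure. The fallback sets out from 2 and returns at 10; it builds ring B through the alkynyl variant of the squarate ring expansion, which runs through a diradical and ends at an isolable quinone.
- Commercial 3,3-diethoxyprop-1-yne is lithiated (n-BuLi, THF, −78 °C) to lithium 3,3-diethoxyprop-1-yn-1-ide F3.
- F3 is added to 2 and quenched with aqueous NH4Cl to give 2,3-bis(benzyloxy)-4-(3,3-diethoxyprop-1-yn-1-yl)-4-hydroxycyclobut-2-en-1-one F4 (racemic).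
- Heating F4 (PhMe, 110 °C) should give the quinone 2,3-bis(benzyloxy)-5-(diethoxymethyl)cyclohexa-2,5-diene-1,4-dione F5, by enynylketene formation, ring closure and transfer of the hydroxyl hydrogen to the ring; this is known for alkyl-type alkyne substituents.
- Reduction with Na2S2O4 (aqueous THF) gives the hydroquinone 2,3-bis(benzyloxy)-5-(diethoxymethyl)benzene-1,4-diol F2, which is methylated directly (Me2SO4, K2CO3, acetone) to 10.

Step 6. Discrimination between the two catechol oxygens may be poor, giving the regioisomeric ether and the dibenzyl ether as well. The fallback sets out from 12 and returns at 14; it reverses the order of alkylation and relies on nucleophilicity, not acidity. Compound 12 is deprotonated twice (NaH, 2.2 equiv, DMSO) and treated with MeI (1.0 equiv). In the dianion the C3 phenoxide is not conjugated with the formyl group and is the more nucleophilic site, so methylation there should give 4-hydroxy-2,3,5-trimethoxybenzaldehyde F6. Benzylation of its remaining phenol (BnBr, K2CO3, DMF) gives 14.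

Further compounds
F1 | step 2 | 2,3-bis(benzyloxy)-4-(3,3-diethoxyprop-1-en-2-yl)-4-hydroxycyclobut-2-en-1-one (racemic) | O=C1C(OCc2ccccc2)=C(OCc2ccccc2)C1(O)C(=C)C(OCC)OCC
F2 | step 2 | 2,3-bis(benzyloxy)-5-(diethoxymethyl)benzene-1,4-diol | CCOC(OCC)c1cc(O)c(OCc2ccccc2)c(OCc2ccccc2)c1O
F3 | step 3 | lithium 3,3-diethoxyprop-1-yn-1-ide | [Li]C#CC(OCC)OCC
F4 | step 3 | 2,3-bis(benzyloxy)-4-(3,3-diethoxyprop-1-yn-1-yl)-4-hydroxycyclobut-2-en-1-one (racemic) | O=C1C(OCc2ccccc2)=C(OCc2ccccc2)C1(O)C#CC(OCC)OCC
F5 | step 3 | 2,3-bis(benzyloxy)-5-(diethoxymethyl)cyclohexa-2,5-diene-1,4-dione | O=C1C=C(C(OCC)OCC)C(=O)C(OCc2ccccc2)=C1OCc1ccccc1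
F6 | step 6 | 4-hydroxy-2,3,5-trimethoxybenzaldehyde | COc1cc(C=O)c(OC)c(OC)c1O
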